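The readings stem from a simulated flask for an exercise, and the scatter is random.

Take the ratio of two times: the 4.0 min your charge spends in the vessel (in winter, on average), and the relaxation time in which the gap between G and its plateau shrinks by a factor e.

| flask | D | remark | time |
|---|---|---|---|
| beta | 33 mM | run made earlier |  |
| zeta | 22 mM | run made earlier |  |
| eta | 50 mM | run made earlier |  |
| summer | 33 mM | a tube with plug flow, the mixed feed as stated, residence time 4.0 min | 4.0 min |
| winter | 33 mM | a single well-mixed tank run continuously and read at steady state, 4.0 min in it on average |  |
| midnight | 33 mM | a closed flask charged with all of it at once and left for 4.0 min | 4.0 min |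

- beta (time / min: G / %): 0.200: 42.5; 0.417: 58.0; 1.00: 63.9; 2.50: 62.7
- zeta (time / min: G / %): 0.667: 63.2; 1.33: 64.7; 2.00: 63.3; 2.50: 63.2
- eta (time / min: G / %): 0.333: 52.9; 0.833: 63.1; 1.50: 63.0; 2.50: 62.5

(scatter of a reading: 0.3 percentage points)

- in percentages every species weighs as the D in it: one E counts as two
- for G the E are counted in
- the stated concentrations are those of everything mixed, before any reaction; amounts are the same in each set-up
- reactions considered so far: D <-> G; G <-> L; L <-> D; D + G <-> E
- the earlier runs were made in a closed, stirred flask
- in an amount of G, one E counts as one G

* the set-up with the highest amount of G at the outlet or at the end, in percent of the D put in ("none" if the first two lie within 2 percentage points) (summer / winter / midnight / none)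
* amount of G at the outlet or at the end, in percent of the D put in, summer
* amount of G at the outlet or at the end, in percent of the D put in, winter
* amount of G at the outlet or at the end, in percent of the D put in, midnight

Read the relaxation time from the beta run. The plateau reading is 63.9 %, and G stands at 42.5 % after 0.200 min. You integrate a first-order approach, so the gap falls exponentially, and the reading gives 0.183 min. You therefore hold the charge for 21.9 relaxation times: call this the holding number.

In a closed flask or a plug-flow tube, the share of the gap left is exp of minus that number, hardly any, so I take the late beta reading, 62.7 %. A well-mixed tank spreads the ages, and its steady-state shortfall is one over one plus the holding number, 4.37 % of the plateau. My winter figure is thus 60.0 %.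

The forecast gives 62.4 % for summer and midnight and 59.8 % for winter, and names none as best: “Plug flow and the closed flask are the same history”.

The flasks give 62.8 % in summer, 62.8 % at midnight and 60.5 % in winter, so best is none.

    D ⇌ G (K = 3.10, k = 0.0580 s⁻¹)
    G ⇌ L (K = 0.240, k = 0.00420 s⁻¹)
    L ⇌ D (k = 0.00490 s⁻¹)
    D + G ⇌ E, settled at all times (K = 12.0 M⁻¹)

At midnight, the half-life of D by its forward step into G, 0.20 min, is shorter than the 2.8 min of free G by its forward step into L, and L stands at 14.0 % at the end. With a holding number of 21.9, winter ends 2.3 percentage points below summer. Left 40.0 min, summer has a holding number of 219, and it reads 62.8 %.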